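The question is what stops the theta flask, because a move at 15 h pays only if it lifts that stop by more than 2 percentage points.

common to all: electrophile 0.050 M; temperature 40 °C

|  | nucleophile | remark | time |
|---|---|---|---|
| theta | 1 equiv | the very flask that is asked about, followed so far |  |
| gamma | 2 equiv | run made earlier |  |
| flask | 1.00 equiv |  | 15 h |

| run | time / h | target / % |
|---|---|---|
| theta | 0.833 | 19 |
| theta | 2.50 | 35 |
| theta | 4.00 | 41 |
| theta | 6.00 | 45 |
| theta | 10.0 | 47 |
| theta | 12.0 | 46 |
| gamma | 0.200 | 14 |
| gamma | 0.667 | 34 |
| gamma | 1.00 | 40 |
| gamma | 1.50 | 51 |
| gamma | 2.50 | 57 |
| gamma | 3.00 | 66 |

(readings scatter by 1.5 percentage points)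

- Tuesday's: at 15 h add nucleophile, 50.0% of the amount charged, then wait 15 h
- Friday's: at 15 h take out 90% of the acid set free then present, then wait 15 h
- Monday's: change nothing and wait 15 h more
- Wednesday's: at 15 h raise the temperature by 10 K, then wait 15 h

- percent here means electrophile units held: one self-condensation product counts as two
- additions leave the volume as it is
- what may be going on: 2 electrophile -> self-condensation product; electrophile + nucleophile -> acid set free + target; nucleophile + acid set free <-> protonated nucleophile
- the earlier runs do not show what temperature does; that part of a forecast is a guess

- target, in percent of the electrophile first charged, at 15 h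
- what to do for the largest gain in target; "none" if nothing gains more than 2 percentage points (Tuesday's / Friday's / Monday's / Wednesday's / none)
- target present, in percent of the electrophile first charged, after Friday's
- target present, in percent of the electrophile first charged, after Wednesday's

Turn it round. For waiting to win, the theta flask would still have to be climbing, yet from 6.00 h to 12.0 h its readings rise by 1 point, less than the scatter of 1.5 points. The gamma run, with twice the nucleophile, reads 66% at 3.00 h, more than the theta flask ever shows, so the electrophile allows more and you should look at the nucleophile. If the acid set free by each target ties up a second nucleophile as protonated nucleophile, each target costs two nucleophile, and you get the nucleophile ceiling C, the target, in percent of the electrophile charged, at which n equivalents of nucleophile are used up so long as every acid set free is held that way: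

C = n / 2 = 50.0%

The theta reading of 47% at 10.0 h stands 3 points below C, which points to nucleophile as the limiting reagent. Tuesday's addition lifts C:

C′ = 75.0%

Tuesday's would fail for certain if less than 2 points of free electrophile remained at 15 h. The readings do not show that amount, so you take a risk in committing to a target near those late readings and to Tuesday's.

The forecast says 47%, Tuesday's, 48.5% after Friday's and 48.5% after Wednesday's, reasoning “so protonation is strong and nucleophile is nearly spent”.

The flask gives 48.6%, Tuesday's with a gain of 11 points, 51.0% after Friday's and 51.4% after Wednesday's.

    2 electrophile → self-condensation product (k = 6.20 × 10⁻⁴ /M/s, Ea = 83.0 kJ/mol)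
    electrophile + nucleophile → acid set free + target (k = 0.00210 /M/s, Ea = 65.0 kJ/mol)
    nucleophile + acid set free ⇌ protonated nucleophile, settled at all times (K = 10000 /M, ΔH = −4.00 kJ/mol)
    (constants at 40 °C)

The theta flask stands 1.4 points under C at 15.0 h with 4.79% of its nucleophile free, and the depletion of nucleophile together with its joining to the acid set free is part of why its target goes no higher: the simulated run without that joining reaches 68.5%. Tuesday's gain of 11 points stays within the 13.5% of electrophile left, which leaves target under C′. The neighbour flask with 1.70 equiv has a C of 85.0% but holds 74.0% of target at 15.0 h, with 13% of its nucleophile free and 21.6% of its electrophile in self-condensation product.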